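**Earlier runs.** In the beta run, at its last reading, I followed the electrophile by a halving time of 0.903 min, the time multiplied by the part of electrophile left and divided by the part gone. For a reactant falling by second order against an equal partner this stays constant, and the part left is the halving time over itself plus the time.

| setting | delta | beta | Tuesday's | Thursday's |
|---|---|---|---|---|
| electrophile | 0.50 M | 0.50 M | 0.50 M | 0.50 M |
| nucleophile | 0.90 equiv | 0.90 equiv | 0.900 equiv | 0.900 equiv |
| free base | 0.63 equiv | 1.1 equiv | 1.00 equiv | 1.50 equiv |
| remark | run made earlier | run made earlier |  |  |
| time |  |  | 10 min | 10 min |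

| run | time / min | electrophile / % | target / % |
|---|---|---|---|
| delta | 0.417 | 68.3 | 22.6 |
| delta | 0.833 | 52.8 | 27.5 |
| delta | 1.33 | 41.2 | 32.6 |
| delta | 2.50 | 28.1 | 30.7 |
| delta | 5.00 | 19.0 | 28.0 |
| beta | 0.417 | 67.9 | 20.8 |
| beta | 0.833 | 52.3 | 30.3 |
| beta | 1.33 | 40.7 | 32.4 |
| beta | 2.50 | 26.4 | 34.0 |
| beta | 5.00 | 15.3 | 27.3 |

(readings scatter by 1 percentage point)

* part of the electrophile that has reacted at the end, Tuesday's
* part of the electrophile that has reacted at the end, Thursday's
* what raising the equivalents of free base from its lowest to its highest value here does to the part of the electrophile that has reacted (changes below 5 percentage points count as none) (it falls / no change / it rises)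

- steps under discussion: electrophile <-> dormant form; electrophile + nucleophile -> acid set free + target; nucleophile + acid set free <-> protonated nucleophile; acid set free + free base <-> salt of the base; 2 free base -> self-condensation product; target <-> isomer of the product
- what has gone from electrophile into another species counts as reacted, even if it can come back

**The chain.** The beta run gave 0.913 min at 0.833 min and 0.903 min at 5.00 min, constant within the scatter, and held constant this reading pointed to 8.28% of the electrophile left at 10 min. The delta run, with 0.63 equiv of free base, gave 0.977 min at 2.50 min and 1.17 min at 5.00 min. Interpolating on the free base, I put Tuesday's flask at 0.961 min at that time, and I held Thursday's flask at the beta reading.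

**The weak link.** A constant halving time was the doubtful step, since the nucleophile, the limiting reagent at 0.900 equiv, is no equal partner. So I stretched both flasks by the factor the delta run showed over its last doubling of time, 1.20. That put Tuesday's flask, by my estimate, at 10.3% of the electrophile left and 89.7% reacted, and Thursday's at 9.78% left and 90.2% reacted, and I read the gap of 0.52 percentage points as no change.

**The forecast.** It gave 90% and 92%, and for the trend it rises, saying that “the part reacted rises modestly”; there my reckoning differs.

**The result.** The simulation gave 88.0% reacted for Tuesday's flask and 88.8% for Thursday's, a change of 0.81 points, so no change.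

    electrophile ⇌ dormant form (K = 1.70, k = 0.00340 s⁻¹)
    electrophile + nucleophile → acid set free + target (k = 0.0360 L mol⁻¹ s⁻¹)
    nucleophile + acid set free ⇌ protonated nucleophile, settled at all times (K = 3800 L mol⁻¹)
    acid set free + free base ⇌ salt of the base, settled at all times (K = 1900 L mol⁻¹)
    2 free base → self-condensation product (k = 0.00290 L mol⁻¹ s⁻¹)
    target ⇌ isomer of the product (K = 1.70, k = 0.00610 s⁻¹)

**Halving times.** At the end Thursday's flask held 0.179 M of self-condensation product against 0.0849 M in Tuesday's. Reckoned as the 0.903 min of the beta run was, Tuesday's halving time went from 0.979 min at 5.00 min to 1.36 min at 10.0 min. Thursday's went from 0.907 min at 5.00 min to 1.26 min at 10.0 min.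

The data stem from a simulated flask with made-up constants; the scatter is artificial.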